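## Retrosynthetic overview
1. Stypandrol ⇒ twofold Michael–Dieckmann benzannulation. Both acetyl/methyl-bearing rings (rings A and A', C1–C4) open to a 2,2'-biphenol bis(ortho-toluate) plus two molecules of 4-methoxypent-3-en-2-one.
2. Key disconnection: the two aryl C–O bonds of that biphenol (future O8/O8') ⇒ twofold ester-directed C–H hydroxylation of dimethyl 4,4'-dimethylbiphenyl-3,3'-dicarboxylate.
3. Biaryl diester ⇒ reductive homocoupling of methyl 5-bromo-2-methylbenzoate. The bromine fixes the 7,7' bond and the ester fixes where oxygen enters, so nothing depends on the regiochemistry of a phenol coupling.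
4. Ring order: rings B and B' (C5–C8) are bought, joined and then oxygenated. Rings A and A' are formed last, both in one operation, without protecting groups.

Assumption: the SMILES carries no stereodescriptor, and the 7,7' axis has only two ortho OH and two ortho H and rotates freely at room temperature, so the target is treated as one achiral compound with no stereocentre to set.

## Route

Step 1
Reactants: 1 methyl 5-bromo-2-methylbenzoate (2 equiv)
Product: 2 dimethyl 4,4'-dimethyl-[1,1'-biphenyl]-3,3'-dicarboxylate
Conditions: NiBr2(PPh3)2 (10 mol %), Zn dust (1.5 equiv), Et4NI (1 equiv), THF, 50 °C, 12 h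
Reagents that add atoms: none
Why: Nickel-catalysed reductive (Ullmann-type) homocoupling, in which Zn generates zerovalent nickel that inserts into the unhindered C–Br bond (para to CH3, meta to the ester) and the resulting diarylnickel reductively eliminates the symmetrical biaryl, methyl esters being inert under these conditions and no stereocentre being formed.

Step 2
Reactants: 2 dimethyl 4,4'-dimethyl-[1,1'-biphenyl]-3,3'-dicarboxylate
Product: 4 dimethyl 2,2'-dihydroxy-4,4'-dimethyl-[1,1'-biphenyl]-3,3'-dicarboxylate, via bis(trifluoroacetate) 3 (not isolated)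
Conditions: [RuCl2(p-cymene)]2 (5 mol %), AgOCOCF3 (20 mol %), PhI(OCOCF3)2 (3.0 equiv), CF3CO2H/(CF3CO)2O 3:1, 80 °C, sealed tube, 16 h; then MeOH, aq NaHCO3, rt
Reagents that add atoms: [bis(trifluoroacetoxy)iodo]benzene, O=C(OI(OC(=O)C(F)(F)F)c1ccccc1)C(F)(F)F (source of the new aryl oxygen); trifluoroacetic acid, OC(=O)C(F)(F)F (solvent pool that exchanges carboxylate with it)
Why: Proposed new method: twofold ester-directed C–H hydroxylation at the two inner (bay) C2–H/C2'–H bonds of a biaryl, a C–H bond type (flanked by the weak directing group on one side and an aryl ring on the other) on which this chemistry has not been shown and which here creates a 2,2'-biphenol; the ester carbonyl binds the cationic divalent ruthenium trifluoroacetate, the only free ortho C–H (the other ortho site carries CH3) is cleaved by carboxylate-assisted metalation to a five-membered ruthenacycle while the neighbouring ring twists out of plane to make room, PhI(OCOCF3)2 oxidises this to tetravalent ruthenium, and C–O reductive elimination gives the aryl trifluoroacetate, which is electron-poor and therefore shielded from over-oxidation and from dibenzofuran closure until the mild hydrolysis, the first C–O bond also increasing the biaryl twist and so exposing the second bay C–H; the closest known reaction type is ruthenium-catalysed ortho-hydroxylation of simple alkyl benzoates in CF3CO2H/(CF3CO)2O.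

Step 3
Reactants: 4 dimethyl 2,2'-dihydroxy-4,4'-dimethyl-[1,1'-biphenyl]-3,3'-dicarboxylate; 5 (E)-4-methoxypent-3-en-2-one (3.0 equiv)
Product: 8 stypandrol, via tetralithio tetraanion 6 (not isolated), via bis(methoxytetralone) 7 (not isolated)
Conditions: LiN(iPr)2 (4.5 equiv, commercial solution), THF/DMPU 10:1, −78 °C, 1 h; 5, −78 °C → rt, 12 h, Ar; then degassed 2 M HCl, rt
Reagents that add atoms: none
Why: Twofold Staunton–Weinreb annulation (tandem Michael addition, Dieckmann condensation, elimination), in which LiN(iPr)2 removes both phenolic and both ortho-toluate CH3 protons (the lithium phenoxides suppress intermolecular ester self-condensation), each benzylic carbanion adds to the methoxy-bearing β-carbon of the vinylogous ester 5, the resulting enolate closes onto the adjacent ester, and loss of methanol with tautomerisation gives the aromatic 2-acetyl-3-methyl-1-naphthol ring, so the four transient stereocentres of 7 vanish and the di-ortho-substituted 7,7' axis of 8 is not stereogenic.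

## Compound list
1 | methyl 5-bromo-2-methylbenzoate | COC(=O)c1cc(Br)ccc1C | starting material
2 | dimethyl 4,4'-dimethyl-[1,1'-biphenyl]-3,3'-dicarboxylate | COC(=O)c1cc(ccc1C)-c1ccc(C)c(C(=O)OC)c1 | intermediate
3 | dimethyl 4,4'-dimethyl-2,2'-bis(trifluoroacetoxy)-[1,1'-biphenyl]-3,3'-dicarboxylate (not isolated) | COC(=O)c1c(OC(=O)C(F)(F)F)c(ccc1C)-c1ccc(C)c(C(=O)OC)c1OC(=O)C(F)(F)F | intermediate
4 | dimethyl 2,2'-dihydroxy-4,4'-dimethyl-[1,1'-biphenyl]-3,3'-dicarboxylate | COC(=O)c1c(O)c(ccc1C)-c1ccc(C)c(C(=O)OC)c1O | intermediate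
5 | (E)-4-methoxypent-3-en-2-one (catalogue enol ether of acetylacetone) | CO/C(C)=C/C(C)=O | starting material
6 | tetralithium salt of 4, deprotonated at both OH and both aryl CH3 groups (not isolated) | [Li+].[Li+].[Li+].[Li+].COC(=O)c1c([O-])c(ccc1[CH2-])-c1ccc([CH2-])c(C(=O)OC)c1[O-] | intermediate
7 | 2,2'-diacetyl-8,8'-dihydroxy-3,3'-dimethoxy-3,3'-dimethyl-3,3',4,4'-tetrahydro-[7,7'-binaphthalene]-1,1'(2H,2'H)-dione, mixture of diastereomers, drawn neutral (not isolated) | CC(=O)C1C(=O)c2c(O)c(ccc2CC1(C)OC)-c1ccc2CC(C)(OC)C(C(C)=O)C(=O)c2c1O | intermediate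
8 | stypandrol, 1,1'-(1,1',8,8'-tetrahydroxy-3,3'-dimethyl-[7,7'-binaphthalene]-2,2'-diyl)diethanone, no stereocentre | CC(=O)c1c(C)cc2ccc(-c3ccc4cc(C)c(C(C)=O)c(O)c4c3O)c(O)c2c1O | target

## Step count and risks
Total step count: 3. Longest linear sequence: 3 (1 → 2 → 4 → 8).

**Step 2 (the proposed new step).**
- Risk: the bay C–H may be too shielded for the capped ruthenium, giving no reaction or only the mono-phenol.
- The fallback sets out from 2 and comes back at 4, using known carboxylate-directed palladium chemistry.
- Saponify 2 (LiOH, THF/H2O, 60 °C) to 4,4'-dimethyl-[1,1'-biphenyl]-3,3'-dicarboxylic acid F1.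
- Hydroxylate both positions ortho to the carboxylates with Pd(OAc)2 (20 mol %), KOAc, benzoquinone, O2 (1 atm), DMA, 115 °C. A strongly binding anionic carboxylate and a flat square-planar divalent palladium replace the weak ester donor and the piano-stool ruthenium. This gives 2,2'-dihydroxy-4,4'-dimethyl-[1,1'-biphenyl]-3,3'-dicarboxylic acid F2.
- Alkylate only the carboxylates (MeI, KHCO3, DMF, rt) to reach 4.

**Step 3.**
- Risk: the tetraanion may be poorly soluble or basic enough to enolise 5 instead of adding to it, and the phenoxide slows the Dieckmann closure.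
- The fallback sets out from 4 and comes back at 8. It swaps the unprotected polyanion for a protected bis(toluate) carrying one charge per ring.
- Treat 4 with NaH and MOMCl in DMF (0 °C → rt) to give dimethyl 2,2'-bis(methoxymethoxy)-4,4'-dimethyl-[1,1'-biphenyl]-3,3'-dicarboxylate F3, a standard 2-alkoxy-6-methylbenzoate substrate for this annulation.
- LiN(iPr)2 (2.4 equiv), then 5, THF, −78 °C → rt gives 8,8'-bis-O-(methoxymethyl)stypandrol F4.
- HCl in MeOH at 40 °C removes both acetals to give 8.

**Step 1.**
- Risk: hydrodebromination or stalling of the nickel cycle.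
- The fallback sets out from 1 and comes back at 2. It replaces the reductive homocoupling by a redox-neutral cross-coupling.
- Half of 1 is borylated (B2pin2, PdCl2(dppf), KOAc, dioxane, 90 °C) to methyl 2-methyl-5-(4,4,5,5-tetramethyl-1,3,2-dioxaborolan-2-yl)benzoate F5.
- F5 is joined to the other half of 1 by Suzuki–Miyaura coupling (PdCl2(dppf), K2CO3, dioxane/H2O, 90 °C) to give 2.

## Further compounds
F1 | step 2 | 4,4'-dimethyl-[1,1'-biphenyl]-3,3'-dicarboxylic acid | Cc1ccc(cc1C(=O)O)-c1ccc(C)c(C(=O)O)c1
F2 | step 2 | 2,2'-dihydroxy-4,4'-dimethyl-[1,1'-biphenyl]-3,3'-dicarboxylic acid | Cc1ccc(c(O)c1C(=O)O)-c1ccc(C)c(C(=O)O)c1O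
F3 | step 3 | dimethyl 2,2'-bis(methoxymethoxy)-4,4'-dimethyl-[1,1'-biphenyl]-3,3'-dicarboxylate | COCOc1c(ccc(C)c1C(=O)OC)-c1ccc(C)c(C(=O)OC)c1OCOC
F4 | step 3 | 8,8'-bis-O-(methoxymethyl)stypandrol | CC(=O)c1c(C)cc2ccc(c(OCOC)c2c1O)-c1ccc2cc(C)c(C(C)=O)c(O)c2c1OCOC
F5 | step 1 | methyl 2-methyl-5-(4,4,5,5-tetramethyl-1,3,2-dioxaborolan-2-yl)benzoate | COC(=O)c1cc(ccc1C)B1OC(C)(C)C(C)(C)O1
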